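Decide first how long the complex with two exchanged lives once its making has stopped, then rank the flasks by that clock.

| flask | starting complex | incoming ligand | temperature | remark | time |
|---|---|---|---|---|---|
| alder | 0.050 M | 0.014 M | −25 °C | run made earlier |  |
| maple | 0.050 M | 0.053 M | −14 °C | run made earlier |  |
| Thursday's | 0.050 M | 0.0500 M | −20 °C |  | 40 min |
| Saturday's | 0.050 M | 0.0120 M | −20 °C |  | 40 min |
| Monday's | 0.050 M | 0.100 M | −20 °C |  | 40 min |
| Sunday's | 0.050 M | 0.200 M | −20 °C |  | 40 min |

| run | time / min | complex with two exchanged / % | starting complex / % |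
|---|---|---|---|
| alder | 1.50 | 0 | 42.4 |
| alder | 3.00 | 1.4 | 40.3 |
| alder | 6.00 | 0 | 37.9 |
| alder | 10.0 | 0 | 36.9 |
| alder | 20.0 | 0.1 | 34.4 |
| maple | 1.50 | 10.3 | 19.3 |
| maple | 3.00 | 13.8 | 14.7 |
| maple | 6.00 | 16.4 | 11.9 |
| maple | 10.0 | 12.4 | 10.1 |
| maple | 20.0 | 4.6 | 9.2 |

(each reading ± 1 percentage point)



- all flasks from highest to lowest amount of complex with two exchanged, in percent of the starting complex charged, at 40 min (Thursday's / Saturday's / Monday's / Sunday's)
- the same order at 8.0 min (Thursday's / Saturday's / Monday's / Sunday's)
- the amount of complex with two exchanged, in percent of the starting complex charged of the flask you put first, at 40 min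
- the amount of complex with two exchanged, in percent of the starting complex charged of the flask you put last, at 40 min

In the maple run this complex reads 16.4% at 6.00 min and 4.6% at 20.0 min, while the starting complex moves from 11.9% to 9.2%. I therefore treat that stretch as pure loss. Let h be the time in which the amount falls to half.

h at −14 °C = 7.63 min

My guess for the colder bath is a rate lower by a factor of 2:

h at −20 °C = 15.3 min

From 8.0 min to 40 min is 32.0 min. Counting the whole charge as this complex at 8.0 min, the clock leaves 23.4% at 40 min, and that is my first figure for the top.

The weak link is the start of the stretch. 16.4% is the peak reading, so making may still have been running there. Take the later pair instead, remembering that the last reading carries a scatter of 1 percentage point: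

h at −14 °C = 6.99 min

h at −20 °C = 14.0 min, the half-life of the complex with two exchanged in the colder bath

Kept from 8.0 min to 40 min: 20.5%

I commit to that figure for the top. Sunday's holds the most ligand, so I expect it to lead at 8.0 min. I expect Monday's to go on making it for longer, start its clock later and lead at 40 min.

The forecast gave Monday's > Thursday's > Saturday's > Sunday's at 40 min and Monday's > Sunday's > Thursday's > Saturday's at 8.0 min, with top 10% and low 0.2%, holding that Monday's “should build most and persist”. Its top lies below mine.

The flask gives Monday's > Sunday's > Thursday's > Saturday's at 40 min and Sunday's > Monday's > Thursday's > Saturday's at 8.0 min, with top 20.0% and low 0.387%.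

    leaving ligand + complex with two exchanged → side product (k = 0.0320 M⁻¹ s⁻¹, Ea = 49.0 kJ mol⁻¹)
    starting complex ⇌ dormant form (K = 0.890, k = 0.0410 s⁻¹, Ea = 67.0 kJ mol⁻¹, ΔH = −11.0 kJ mol⁻¹)
    crystals ⇌ leaving ligand, rate k3*(cs3 - [leaving ligand]) while solid is left; crystals form when [leaving ligand] > cs3 (solubility = 26.0 mM, k = 0.190 s⁻¹)
    complex with one exchanged + incoming ligand → leaving ligand + complex with two exchanged (k = 0.0640 M⁻¹ s⁻¹, Ea = 57.0 kJ mol⁻¹)
    starting complex + incoming ligand → leaving ligand + complex with one exchanged (k = 0.410 M⁻¹ s⁻¹, Ea = 41.0 kJ mol⁻¹)
    (constants at −20 °C)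

Sunday's held 71.9% at 8.0 min, then fell in a pseudo-first-order way while side product rose to 84.5% at 40.0 min; at 40 min leaving ligand stood at 0.0260 M beside 0.0318 M of crystals, and the half-life h turns that amount into 14.7% against the flask's 15.5%. Thursday's, with leaving ligand at 0.0260 M at 20.0 min and 0.0260 M at 40.0 min, went from 9.21% to 3.46% of the complex with two exchanged over those times, and the half-life h gives 3.42%. Monday's was still making it over those minutes, its complex with one exchanged going from 20.9% to 11.6%, and the half-life h applied to its 39.5% gives 14.7% where the flask held 20.0%.

The runs are calculated with made-up constants; noise was put on by code.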